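Target 35 ⇒ angeloylation of the C1 hydroxyl and Evans–Tishchenko reduction (C1 ketone / C3 hydroxyl, epoxy aldehyde 31 from tiglic acid) ⇒ tricyclic β-hydroxy ketone 27.
27 ⇒ C2–C3 aldol closure of the seven-membered ring from keto aldehyde 25. The feature used: C1 and C3 each adjoin a quaternary carbon (C11 of the four-membered ring, C4 = CMe2), so the acetyl on C11 enolises only at C2 and the aldehyde on C4 cannot enolise; C11 and C5 are cis-1,3 on the cyclobutane, holding both chains on the face away from the C7–C9 enone bridge, and the trans C1/C3 dioxygenation follows from C3.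
25 ⇒ triple oxidation of triol 23 ⇐ lactone 21, whose C1–O–C3(=O) ester tether delivers C4 to the C5 cyclobutanone (Reformatsky) and fixes C5 during deoxygenation.
Cyclobutanone 15 ⇒ intramolecular vinylketene–alkene [2+2] of acid 12 (vinylogous Mukaiyama aldol of enal 6 with dienolate 9); the C7 carbinol relays absolute configuration to C6, C10 and C11 and later becomes the enone carbonyl.
Ring order: four- and six-membered rings together (step 8), temporary lactone (step 11, opened in step 14), seven-membered carbocycle last (step 17).

Key step: step 17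

Remark 1: all intermediates carry the target ring numbering (C1 angelate carbinol, C2 CH2, C3 epoxy-ester carbinol, C4 CMe2, C5/C6/C10/C11 cyclobutane, C7 ketone, C8=C9 alkene). "Syn" and "anti" mean toward and away from the C7–C8–C9 bridge.
Remark 2: the C1 configuration taken from (S)-but-3-yn-2-ol is erased in step 16, so either enantiomer of the alkynol would serve. The sense of induction of the chiral controllers in steps 5 and 17 is to be assigned on the first run; both enantiomers of each are available.

Step 1
Reactants: 1 (S)-but-3-yn-2-ol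
Product: 3 (2S,3E)-4-iodo-3-methylbut-3-en-2-ol, via alkenylalane 2 (not isolated)
Conditions: Me3Al (3 equiv), Cp2ZrCl2 (0.25 equiv), CH2Cl2, 0 °C to rt; then I2, THF, −30 °C; aq. NaHCO3/Na2S2O3
Reagents that add atoms: trimethylaluminium, C[Al](C)C; iodine, II
Why: Zirconium-catalysed carboalumination adds methyl and aluminium syn across the alkyne with methyl on the internal carbon, and iodinolysis with retention should give the (E)-iodide without touching the carbinol centre.

Step 2
Reactants: 3 (2S,3E)-4-iodo-3-methylbut-3-en-2-ol
Product: 4 4-methoxybenzyl ether of 3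
Conditions: NaH, 4-methoxybenzyl chloride, Bu4NI (cat.), THF/DMF, 0 °C to rt
Reagents that add atoms: 4-methoxybenzyl chloride, COc1ccc(CCl)cc1
Why: Williamson etherification of the alkoxide; the vinyl iodide has no β-hydrogen for elimination and the stereocentre is not involved.

Step 3
Reactants: 4 4-methoxybenzyl ether of 3
Product: 6 (2E,4S)-4-[(4-methoxybenzyl)oxy]-3-methylpent-2-enal, via alkenyllithium 5 (not isolated)
Conditions: t-BuLi (2.1 equiv), Et2O, −78 °C; DMF, −78 to 0 °C; aq. NH4Cl
Reagents that add atoms: N,N-dimethylformamide, CN(C)C=O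
Why: Iodine–lithium exchange proceeds with retention of alkene geometry and formylation of the alkenyllithium with DMF should give the (E)-enal.

Step 4
Reactants: 7 methyl 3-methylbut-2-enoate
Product: 9 tert-butyl[(1-methoxy-3-methylbuta-1,3-dien-1-yl)oxy]dimethylsilane, via lithium dienolate 8 (not isolated)
Conditions: LDA, THF, −78 °C; TBSCl, DMPU, −78 °C to rt
Reagents that add atoms: tert-butyldimethylsilyl chloride, CC(C)(C)[Si](C)(C)Cl
Why: γ-Deprotonation of the enoate gives the cross-conjugated lithium dienolate, which is O-silylated to the silyl dienol ether (silyl ketene acetal formation).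

Step 5
Reactants: 6 (2E,4S)-4-[(4-methoxybenzyl)oxy]-3-methylpent-2-enal; 9 silyl dienol ether
Product: 10 methyl (2E,5S,6E,8S)-5-hydroxy-8-[(4-methoxybenzyl)oxy]-3,7-dimethylnona-2,6-dienoate
Conditions: SiCl4 (1.1 equiv), binaphthyldiamine-derived chiral bisphosphoramide (5 mol%), iPr2NEt (10 mol%), CH2Cl2, −78 °C; aq. NaHCO3
Reagents that add atoms: none
Why: Catalytic asymmetric vinylogous Mukaiyama aldol addition: the phosphoramide-bound trichlorosilyl cation activates the enal for 1,2-attack by the γ-carbon of the dienolate, the catalyst enantiomer (chosen for this sense) shielding one aldehyde face so that the new carbinol (C7) forms as 5S, while the s-trans dienolate gives the 2E enoate and the distant C8 centre has no influence.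

Step 6
Reactants: 10 hydroxy dienoate
Product: 11 methyl (2E,5S,6E,8S)-5-[(tert-butyldimethylsilyl)oxy]-8-[(4-methoxybenzyl)oxy]-3,7-dimethylnona-2,6-dienoate
Conditions: TBSOTf, 2,6-lutidine, CH2Cl2, −78 to 0 °C
Reagents that add atoms: tert-butyldimethylsilyl triflate, CC(C)(C)[Si](C)(C)OS(=O)(=O)C(F)(F)F
Why: Silylation of the secondary allylic alcohol under non-acidic conditions, no stereocentre affected.

Step 7
Reactants: 11 silyl ether ester
Product: 12 (2E,5S,6E,8S)-5-[(tert-butyldimethylsilyl)oxy]-8-[(4-methoxybenzyl)oxy]-3,7-dimethylnona-2,6-dienoic acid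
Conditions: LiOH, THF/MeOH/H2O, 45 °C; 1 M HCl to pH 4, 0 °C
Reagents that add atoms: lithium hydroxide, [Li+].[OH-]
Why: Saponification of the methyl ester; the silyl and benzyl ethers are stable to hydroxide and the δ-silyloxy group is not positioned for β-elimination.

Step 8
Reactants: 12 dienoic acid
Product: 15 bicyclo[3.1.1]heptan-6-one cycloadduct (C5 cyclobutanone; C9 exocyclic methylene; C7 (S)-silyloxy on the ring face away from C11; C11 methyl syn and (S)-1-(4-methoxybenzyloxy)ethyl anti), via acid chloride 13 (not isolated), via vinylketene 14 (not isolated)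
Conditions: 1-chloro-N,N,2-trimethylprop-1-en-1-amine, CH2Cl2, 0 °C to rt; then slow addition to Et3N, toluene, 110 °C, high dilution
Reagents that add atoms: none
Why: Triethylamine removes HCl through the γ-methyl to give vinylketene 14, which undergoes the intramolecular thermal ketene–alkene [2+2] cycloaddition in the bridged sense usual for a three-atom tether and a trisubstituted alkene (ketene carbonyl C5 to C6, ketene α-carbon C10 to the more substituted C11), suprafacial addition to the (E)-alkene placing the C11 methyl syn and the C1 chain anti, while the (S)-silyloxy group at C7 avoids the C11 methyl (allylic 1,3-strain) and so selects the alkene face that gives C6, C10 and C11 as in the target.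

Step 9
Reactants: 15 cycloadduct
Product: 16 C1 alcohol (cycloadduct without the 4-methoxybenzyl group)
Conditions: DDQ, CH2Cl2/pH 7 buffer, 0 °C to rt
Reagents that add atoms: none
Why: Oxidative cleavage of the electron-rich benzyl ether by DDQ under buffered conditions, which spare the silyl ether, the cyclobutanone and the acid-sensitive exocyclic alkene.

Step 10
Reactants: 16 C1 alcohol; 17 2-bromo-2-methylpropanoyl bromide
Product: 18 C1 2-bromo-2-methylpropanoate of 16
Conditions: pyridine, DMAP (cat.), CH2Cl2, 0 °C to rt
Reagents that add atoms: none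
Why: Acylation of the secondary alcohol with a reactive acyl bromide (nucleophilic catalysis by DMAP); any ring-chain hemiketal with the C5 ketone reverts to the open alcohol as it is consumed.

Step 11
Reactants: 18 bromo ester
Product: 19 bridged hydroxy lactone (C4–C5 bond formed; seven-membered lactone C1–O–C3(=O)–C4 spanning C11 and C5; tertiary C5 hydroxyl syn)
Conditions: SmI2 (2.5 equiv), THF, −78 to −40 °C; aq. NH4Cl
Reagents that add atoms: none
Why: SmI2-mediated intramolecular Reformatsky reaction: reduction of the α-bromo ester gives a trivalent samarium enolate that adds to the strained, non-enolisable cyclobutanone, and because the ester is anchored on the C1 oxygen it can reach C5 only from the face turned toward C11, which sets C4 anti and the hydroxyl syn.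

Step 12
Reactants: 19 hydroxy lactone
Product: 20 C5 methyl oxalate of 19
Conditions: methyl chlorooxoacetate, DMAP, Et3N, CH2Cl2, 0 °C to rt
Reagents that add atoms: methyl chlorooxoacetate, COC(=O)C(Cl)=O
Why: Acylation of the tertiary alcohol with a highly electrophilic acid chloride; elimination is impossible because both β-carbons are a bridgehead or quaternary.

Step 13
Reactants: 20 oxalate
Product: 21 deoxygenated bridged lactone (C5–H syn, C4 anti)
Conditions: Bu3SnH, AIBN, toluene, 110 °C
Reagents that add atoms: none
Why: Radical deoxygenation of a tertiary methyl oxalate with Bu3SnH (Barton–McCombie type): the lactone bridge holds C4 on the C11 side of the C5 radical, so hydrogen can be delivered only on the syn face and C5 is obtained as in the target.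

Step 14
Reactants: 21 lactone
Product: 22 diol (C3 primary alcohol on C4; C1 secondary alcohol; C7 silyl ether retained)
Conditions: LiAlH4, THF, 0 °C to rt; aq. sodium potassium tartrate
Reagents that add atoms: none
Why: Hydride reduction of the lactone to the diol; the silyl ether and the isolated alkene are inert to LiAlH4.

Step 15
Reactants: 22 diol
Product: 23 triol (C1, C3 and C7 hydroxyls free)
Conditions: TBAF, THF, rt to 40 °C
Reagents that add atoms: none
Why: Fluoride-induced desilylation under non-acidic conditions, which protects the exocyclic alkene next to the cyclobutane from cationic rearrangement.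

Step 16
Reactants: 23 triol
Product: 25 bicyclo[3.1.1]heptenone keto aldehyde (C7 enone; C11 with syn methyl and anti acetyl; C5 with anti C(CH3)2CHO), via exo-methylene ketone 24 (not isolated)
Conditions: (COCl)2, DMSO, CH2Cl2, −78 °C; Et3N (excess), −78 °C to rt, then rt
Reagents that add atoms: none
Why: Swern oxidation converts the three alkoxysulfonium ions, formed together at −78 °C so that no lactol can be over-oxidised to a lactone, into the aldehyde, the methyl ketone and the β,γ-unsaturated ketone 24, and the excess Et3N then moves the exocyclic alkene into conjugation through the doubly activated C8 methylene without enolising the methyl ketone.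

Step 17
Reactants: 25 keto aldehyde
Product: 27 tricyclic β-hydroxy ketone (C1 ketone, (3R)-hydroxyl), via boron enolate 26 (not isolated)
Conditions: (−)-Ipc2BCl, Et3N, Et2O, −78 to −20 °C; then MeOH, pH 7 buffer, H2O2, 0 °C
Reagents that add atoms: none
Why: Ipc2BCl complexes the saturated ketone and Et3N removes a proton from the acetyl methyl (C2), the only enolisable α-position (C11 and C4 are quaternary, C6 is a bridgehead), to give boron enolate 26, which adds through a closed six-membered boron-bridged transition state to the C3 aldehyde held about 3 Å away, forming C2–C3; oxidative work-up frees the β-hydroxy ketone. The closest known reaction type is the diisopinocampheylboron-mediated aldol addition of methyl ketone enolates to aldehydes, used here intramolecularly. The seven-membered ring closes in a 7-(enolexo)-exo-trig mode. The new stereocentre C3 is set by the isopinocampheyl groups on boron (reagent control), because the two aldehyde faces differ only through the remote C7 carbonyl versus C9 methyl of the enone bridge; (3R) is required and the antipodal reagent is used if the first choice favours (3S). The step needs enolisation of the methyl ketone in preference to the enone (whose only acidic site is the vinylogous C9 methyl) and cyclisation in preference to intermolecular aldol, both secured by the cis-1,3 placement of the two chains on the cyclobutane face away from the enone.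

Step 18
Reactants: 28 tiglic acid
Product: 29 (E)-2-methylbut-2-en-1-ol
Conditions: LiAlH4, Et2O, 0 °C to rt
Reagents that add atoms: none
Why: 1,2-Reduction of the carboxylic acid by LiAlH4 with retention of the alkene geometry.

Step 19
Reactants: 29 (E)-2-methylbut-2-en-1-ol
Product: 30 [(2R,3R)-2,3-dimethyloxiran-2-yl]methanol
Conditions: Ti(OiPr)4 (10 mol%), D-(−)-diethyl tartrate (12 mol%), t-BuOOH, 4 Å sieves, CH2Cl2, −20 °C
Reagents that add atoms: tert-butyl hydroperoxide, CC(C)(C)OO
Why: Sharpless asymmetric epoxidation: the titanium–tartrate complex delivers oxygen to one face of the allylic alcohol, D-(−)-tartrate giving the (2R,3R) epoxide with the two methyl groups cis as in the alkene.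

Step 20
Reactants: 30 epoxy alcohol
Product: 31 (2S,3R)-2,3-dimethyloxirane-2-carbaldehyde
Conditions: SO3·py, DMSO, iPr2NEt, CH2Cl2, 0 °C; used as a solution
Reagents that add atoms: none
Why: Parikh–Doering oxidation under mild basic conditions leaves the epoxide intact, and the α-carbon is quaternary so it cannot epimerise.

Step 21
Reactants: 27 tricyclic β-hydroxy ketone; 31 epoxy aldehyde
Product: 32 (1R,3R)-1-hydroxy 3-[(2S,3R)-2,3-dimethyloxirane-2-carboxylate] (trans across C1–C2–C3)
Conditions: SmI2 (30 mol%) premixed with 31 (4 equiv), THF, −10 °C; then 27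
Reagents that add atoms: none
Why: Evans–Tishchenko reduction: the trivalent samarium alkoxide formed in situ binds the C3 hemiacetal and the C1 ketone, and intramolecular hydride transfer from the hemiacetal carbon to the C1 carbonyl on the face cis to the C3 oxygen gives the trans C1 alcohol and leaves the acyl group on the C3 oxygen, the enone being no β-hydroxy ketone and so untouched.

Step 22
Reactants: 32 hydroxy ester; 33 angelic acid
Product: 35 target CNP0149458.1, via mixed anhydride 34 (not isolated)
Conditions: 33, 2,4,6-trichlorobenzoyl chloride, Et3N, toluene, rt; then 32, toluene, 80 °C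
Reagents that add atoms: none
Why: Yamaguchi-type esterification: the alcohol attacks the less hindered angeloyl carbonyl of the mixed anhydride under neutral thermal conditions without a nucleophilic amine catalyst, which should avoid (Z) to (E) isomerisation of the angelate and acyl migration from C3.

Compound list
1 | (S)-but-3-yn-2-ol | C#C[C@H](C)O | starting material
2 | alkenylalane from carboalumination of 1 | C[Al](C)/C=C(\C)[C@H](C)O[Al](C)C | intermediate
3 | (2S,3E)-4-iodo-3-methylbut-3-en-2-ol | I/C=C(\C)[C@H](C)O | intermediate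
4 | 4-methoxybenzyl ether of 3 | I/C=C(\C)[C@H](C)OCc1ccc(OC)cc1 | intermediate
5 | alkenyllithium from 4 | [Li]/C=C(\C)[C@H](C)OCc1ccc(OC)cc1 | intermediate
6 | (2E,4S)-4-[(4-methoxybenzyl)oxy]-3-methylpent-2-enal | O=C/C=C(\C)[C@H](C)OCc1ccc(OC)cc1 | intermediate
7 | methyl 3-methylbut-2-enoate | COC(=O)C=C(C)C | starting material
8 | lithium dienolate of 7 | [Li]OC(OC)=CC(C)=C | intermediate
9 | tert-butyl[(1-methoxy-3-methylbuta-1,3-dien-1-yl)oxy]dimethylsilane | COC(O[Si](C)(C)C(C)(C)C)=CC(C)=C | intermediate
10 | methyl (2E,5S,6E,8S)-5-hydroxy-8-[(4-methoxybenzyl)oxy]-3,7-dimethylnona-2,6-dienoate | COC(=O)/C=C(\C)C[C@H](O)/C=C(\C)[C@H](C)OCc1ccc(OC)cc1 | intermediate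
11 | 5-O-tert-butyldimethylsilyl ether of 10 | COC(=O)/C=C(\C)C[C@H](O[Si](C)(C)C(C)(C)C)/C=C(\C)[C@H](C)OCc1ccc(OC)cc1 | intermediate
12 | (2E,5S,6E,8S)-5-silyloxy-8-(4-methoxybenzyloxy)-3,7-dimethylnona-2,6-dienoic acid | OC(=O)/C=C(\C)C[C@H](O[Si](C)(C)C(C)(C)C)/C=C(\C)[C@H](C)OCc1ccc(OC)cc1 | intermediate
13 | acid chloride of 12 | ClC(=O)/C=C(\C)C[C@H](O[Si](C)(C)C(C)(C)C)/C=C(\C)[C@H](C)OCc1ccc(OC)cc1 | intermediate
14 | vinylketene from 13 | O=C=CC(=C)C[C@H](O[Si](C)(C)C(C)(C)C)/C=C(\C)[C@H](C)OCc1ccc(OC)cc1 | intermediate
15 | bicyclo[3.1.1]heptan-6-one cycloadduct (C5 ketone, C7 silyl ether, C9 methylene, C11 syn-methyl/anti-(S)-1-(4-methoxybenzyloxy)ethyl) | O=C1[C@H]2[C@@H](O[Si](C)(C)C(C)(C)C)CC(=C)[C@@H]1[C@@]2(C)[C@H](C)OCc1ccc(OC)cc1 | intermediate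
16 | C1 alcohol from 15 | O=C1[C@H]2[C@@H](O[Si](C)(C)C(C)(C)C)CC(=C)[C@@H]1[C@@]2(C)[C@H](C)O | intermediate
17 | 2-bromo-2-methylpropanoyl bromide | CC(C)(Br)C(=O)Br | starting material
18 | C1 2-bromo-2-methylpropanoate of 16 | O=C1[C@H]2[C@@H](O[Si](C)(C)C(C)(C)C)CC(=C)[C@@H]1[C@@]2(C)[C@H](C)OC(=O)C(C)(C)Br | intermediate
19 | bridged hydroxy lactone (C5 hydroxyl syn, C4 anti) | C[C@@H]1OC(=O)C(C)(C)[C@]2(O)[C@H]3[C@@H](O[Si](C)(C)C(C)(C)C)CC(=C)[C@@H]2[C@]31C | intermediate
20 | C5 methyl oxalate of 19 | C[C@@H]1OC(=O)C(C)(C)[C@]2(OC(=O)C(=O)OC)[C@H]3[C@@H](O[Si](C)(C)C(C)(C)C)CC(=C)[C@@H]2[C@]31C | intermediate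
21 | deoxygenated bridged lactone (C5–H syn) | C[C@@H]1OC(=O)C(C)(C)[C@@H]2[C@H]3[C@@H](O[Si](C)(C)C(C)(C)C)CC(=C)[C@@H]2[C@]31C | intermediate
22 | diol (C1 and C3 hydroxyls, C7 silyl ether) | C[C@H](O)[C@@]1(C)[C@@H]2[C@@H](O[Si](C)(C)C(C)(C)C)CC(=C)[C@H]1[C@@H]2C(C)(C)CO | intermediate
23 | triol (C1, C3, C7 hydroxyls) | C[C@H](O)[C@@]1(C)[C@@H]2[C@@H](O)CC(=C)[C@H]1[C@@H]2C(C)(C)CO | intermediate
24 | exo-methylene ketone (C7 ketone, C9 methylene, C1 acetyl, C3 aldehyde) | CC(=O)[C@@]1(C)[C@@H]2C(=O)CC(=C)[C@H]1[C@@H]2C(C)(C)C=O | intermediate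
25 | bicyclo[3.1.1]heptenone keto aldehyde (key-step precursor) | CC(=O)[C@@]1(C)[C@@H]2C(=O)C=C(C)[C@H]1[C@@H]2C(C)(C)C=O | intermediate
26 | diisopinocampheylboron enolate of 25 | C=C(OB([C@@H]1C[C@@H]2C[C@H]([C@H]1C)C2(C)C)[C@@H]1C[C@@H]2C[C@H]([C@H]1C)C2(C)C)[C@@]1(C)[C@@H]2C(=O)C=C(C)[C@H]1[C@@H]2C(C)(C)C=O | intermediate
27 | tricyclic (3R)-β-hydroxy ketone (key-step product) | O=C1C[C@@H](O)C(C)(C)[C@@H]2[C@H]3C(=O)C=C(C)[C@@H]2[C@]31C | intermediate
28 | tiglic acid | C/C=C(\C)C(=O)O | starting material
29 | (E)-2-methylbut-2-en-1-ol | C/C=C(\C)CO | intermediate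
30 | [(2R,3R)-2,3-dimethyloxiran-2-yl]methanol | OC[C@@]1(C)O[C@@H]1C | intermediate
31 | (2S,3R)-2,3-dimethyloxirane-2-carbaldehyde | O=C[C@@]1(C)O[C@@H]1C | intermediate
32 | (1R,3R) C1 alcohol, C3 epoxy ester | O[C@@H]1C[C@@H](OC(=O)[C@@]2(C)O[C@@H]2C)C(C)(C)[C@@H]2[C@H]3C(=O)C=C(C)[C@@H]2[C@]31C | intermediate
33 | angelic acid, (Z)-2-methylbut-2-enoic acid | C/C=C(/C)C(=O)O | starting material
34 | angelic 2,4,6-trichlorobenzoic anhydride | C/C=C(/C)C(=O)OC(=O)c1c(Cl)cc(Cl)cc1Cl | intermediate
35 | CNP0149458.1 | C/C=C(/C)C(=O)O[C@@H]1C[C@@H](OC(=O)[C@@]2(C)O[C@@H]2C)C(C)(C)[C@@H]2[C@H]3C(=O)C=C(C)[C@@H]2[C@]31C | target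

Total step count: 22. Longest linear sequence: 18 steps (1–3, 5–17, 21, 22).

Steps most likely to fail

1. Step 17. The isopinocampheyl groups may discriminate poorly between the two nearly enantiotopic aldehyde faces, and hydride transfer from the boron reagent to the aldehyde may compete with enolisation. The fallback sets out from keto aldehyde 25 and returns at 27. The ring is closed with an achiral controller, dicyclohexylboron chloride and Et3N in Et2O at −78 °C, which should give 27 together with its C3 epimer, the (3S)-hydroxy ketone F1. The two diastereomers are separated by chromatography. F1 is returned to the 25/27/F1 manifold by retro-aldol/aldol equilibration (catalytic DBU, THF, 0 °C) and separated again, so that C3 is secured by separation and recycling instead of reagent control.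

2. Step 8. The alkene carries two allylic C–O bonds and may be too poor a nucleophile, so that ketene oligomerisation outruns cycloaddition. The fallback sets out from acid 12 and returns at 15. The acid is coupled with pyrrolidine (EDC·HCl, HOBt, CH2Cl2) to the dienamide F2. Tf2O and 2,4,6-collidine in 1,2-dichloroethane at 80 °C convert F2 into the vinyl keteniminium ion, which is far more electrophilic than the ketene and should add to the same alkene with the same regio- and stereochemical constraints, giving the cyclobutaniminium triflate F3. Hydrolysis with aqueous NaHCO3 gives cyclobutanone 15.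

3. Step 22. Acyl transfer to the neopentyl-type C1 carbinol may be slow, which gives time for isomerisation of the angelate to the tiglate and for 1,3-migration of the epoxy ester. The fallback sets out from 32 and returns at 35. The alcohol is esterified with 2-[bis(2,2,2-trifluoroethoxy)phosphoryl]propanoic acid and DCC in CH2Cl2 (a phosphonoketene is the acylating species and tolerates hindered alcohols) to give the phosphonopropanoate F4, a mixture at the phosphorus-bearing carbon. A (Z)-selective Horner–Wadsworth–Emmons reaction in the Still–Gennari mode (KHMDS, 18-crown-6, THF, −78 °C; acetaldehyde) then builds the angelate double bond on the molecule and gives 35.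

Further compounds
F1 | step 17 | tricyclic (3S)-β-hydroxy ketone, C3 epimer of 27 | O=C1C[C@H](O)C(C)(C)[C@@H]2[C@H]3C(=O)C=C(C)[C@@H]2[C@]31C
F2 | step 8 | pyrrolidine amide of acid 12 | O=C(/C=C(\C)C[C@H](O[Si](C)(C)C(C)(C)C)/C=C(\C)[C@H](C)OCc1ccc(OC)cc1)N1CCCC1
F3 | step 8 | cyclobutaniminium triflate (pyrrolidinium ylidene at C5 of the skeleton of 15) | [O-]S(=O)(=O)C(F)(F)F.C1CC[N+](C1)=C1[C@H]2[C@@H](O[Si](C)(C)C(C)(C)C)CC(=C)[C@@H]1[C@@]2(C)[C@H](C)OCc1ccc(OC)cc1
F4 | step 22 | C1 2-[bis(2,2,2-trifluoroethoxy)phosphoryl]propanoate of 32 | CC(C(=O)O[C@@H]1C[C@@H](OC(=O)[C@@]2(C)O[C@@H]2C)C(C)(C)[C@@H]2[C@H]3C(=O)C=C(C)[C@@H]2[C@]31C)P(=O)(OCC(F)(F)F)OCC(F)(F)F
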